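**Plan**
Ring A is the benzyl ring, numbered C1 (CH2O), C2 (O-aryl), C3 (OH), C5 (OMe); ring B is the 3-hydroxy-5-methylphenyl ring.
Cuts, in retrosynthetic order: (a) the ring A C1–CH2 bond together with the CH2–O(acyl) bond, which gives an aryl bromide, formaldehyde and palmitoyl chloride; (b) the ring A C3–OH bond back to C3–Br; (c) the ether bond from the C2 oxygen to ring B C1'.
Enabling features: the benzylic carbon lies between ring A C1 and the ester oxygen at the oxidation level of formaldehyde, so it is the carbon of a chloromethyl ester. C1 and C3 flank C2 symmetrically about the C2···C5 axis, so both come from the two bromines of a para-methoxy 2,6-dibromophenol.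
Forward order: silylated ring B boronic acid, Chan–Lam ether formation, bromine-to-hydroxyl exchange at C3, silylation, nickel-catalysed three-component coupling at C1, desilylation.
Both arenes are bought, no ring is built, and the chain is joined in the penultimate step. The target has no stereocentre, so no stereocontrol is needed.

Key step: step 6

Remark on the chemistry: the four starting materials are assumed to be commercial, and paraformaldehyde is written as its monomer unit.

**Step 1**
Reactants: 1 3-bromo-5-methylphenol
Product: 2 tert-butyl(3-bromo-5-methylphenoxy)dimethylsilane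
Conditions: TBSCl, imidazole, DMF, rt
Reagents that add atoms: tert-butyldimethylsilyl chloride (TBSCl), CC(C)(C)[Si](C)(C)Cl
Why: Imidazole-promoted silylation of a phenol should mask the ring B hydroxyl as a silyl ether that tolerates the later organolithium, copper and nickel chemistry and is removed by fluoride at the end.

**Step 2**
Reactants: 2 tert-butyl(3-bromo-5-methylphenoxy)dimethylsilane
Product: 5 [3-(tert-butyldimethylsilyloxy)-5-methylphenyl]boronic acid, via aryllithium 3 (not isolated), via lithium aryltriisopropoxyborate 4 (not isolated)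
Conditions: n-BuLi, THF, −78 °C; B(OiPr)3, −78 °C to rt; 1 M HCl, 0 °C
Reagents that add atoms: triisopropyl borate, CC(C)OB(OC(C)C)OC(C)C; water, O
Why: Lithium–bromine exchange, trapping with a trialkyl borate and mild hydrolysis is the standard route to arylboronic acids, and the lithium sits meta to the silyloxy group, so no silyl shift from oxygen to carbon can occur.

**Step 3**
Reactants: 5 [3-(tert-butyldimethylsilyloxy)-5-methylphenyl]boronic acid; 6 2,6-dibromo-4-methoxyphenol
Product: 7 1,3-dibromo-2-[3-(tert-butyldimethylsilyloxy)-5-methylphenoxy]-5-methoxybenzene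
Conditions: Cu(OAc)2, pyridine, Et3N, 4 Å molecular sieves, CH2Cl2, air, rt
Reagents that add atoms: none
Why: Chan–Lam oxidative C–O coupling should form the hindered diaryl ether at room temperature, since 2,6-dihalophenols and silyloxy-substituted arylboronic acids are established partners and the two C–Br bonds are inert to divalent copper under these conditions.

**Step 4**
Reactants: 7 1,3-dibromo-2-[3-(tert-butyldimethylsilyloxy)-5-methylphenoxy]-5-methoxybenzene
Product: 10 3-bromo-2-[3-(tert-butyldimethylsilyloxy)-5-methylphenoxy]-5-methoxyphenol, via aryllithium 8 (not isolated), via lithium aryltrimethoxyborate 9 (not isolated)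
Conditions: n-BuLi (1.0 equiv), THF, −78 °C; B(OMe)3, −78 to 0 °C; AcOH, 30% H2O2, 0 °C to rt
Reagents that add atoms: hydrogen peroxide, OO
Why: One equivalent of n-BuLi should exchange only one of the two equivalent bromines, and borylation followed by boronate oxidation (1,2-aryl shift from boron to oxygen) under weakly acidic conditions should give the C3 phenol with the aryl silyl ether intact, which desymmetrises ring A.

**Step 5**
Reactants: 10 3-bromo-2-[3-(tert-butyldimethylsilyloxy)-5-methylphenoxy]-5-methoxyphenol
Product: 11 tert-butyl{3-bromo-2-[3-(tert-butyldimethylsilyloxy)-5-methylphenoxy]-5-methoxyphenoxy}dimethylsilane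
Conditions: TBSCl, imidazole, DMF, rt
Reagents that add atoms: tert-butyldimethylsilyl chloride (TBSCl), CC(C)(C)[Si](C)(C)Cl
Why: Standard phenol silylation should mask the new C3 hydroxyl so that no free phenol can be acylated or alkylated by the acyl chloride and chloromethyl ester used in the next step.

**Step 6**
Reactants: 11 tert-butyl{3-bromo-2-[3-(tert-butyldimethylsilyloxy)-5-methylphenoxy]-5-methoxyphenoxy}dimethylsilane; 12 hexadecanoyl chloride (palmitoyl chloride); 13 paraformaldehyde
Product: 15 [3-(tert-butyldimethylsilyloxy)-2-[3-(tert-butyldimethylsilyloxy)-5-methylphenoxy]-5-methoxyphenyl]methyl hexadecanoate, via chloromethyl hexadecanoate 14 (not isolated)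
Conditions: 12, 13, ZnCl2 (cat.), neat, 70 °C; then 11, NiBr2·dme (10 mol %), 4,4'-di-tert-butyl-2,2'-bipyridine, Zn, DMA, 50 °C
Reagents that add atoms: none
Why: Formaldehyde inserts into the acyl C–Cl bond of 12 under ZnCl2 catalysis to give the chloromethyl ester 14, in which the future benzylic carbon already carries the palmitoyloxy group; zerovalent nickel (from NiBr2·dme, the bipyridine and Zn) then adds oxidatively to the C–Br bond of 11, the divalent arylnickel bromide captures the acyloxymethyl radical formed by chlorine abstraction from 14, and reductive elimination from trivalent nickel forms the ring A C1–CH2 bond while Zn returns nickel to its low-valent state. The closest known reaction type is the nickel-catalysed reductive cross-electrophile coupling of aryl bromides with alkyl halides, including alpha-oxygenated alkyl chlorides generated in the same flask, and the capture of alpha-acyloxyalkyl radicals by arylnickel species. No ring is closed and no stereocentre is formed. The step needs cross-coupling over homo-coupling, which the different activation of the two electrophiles secures (two-electron oxidative addition at the C(sp2)–Br bond, one-electron activation of the alpha-acyloxy C(sp3)–Cl bond), and it needs a single site on ring A, which the one remaining bromine at C1 fixes. Esterification of the benzylic oxygen in the presence of two phenolic oxygens is secured because the ester arrives preformed on the carbon fragment and both phenols are silyl ethers inert to Zn and ZnCl2.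

**Step 7**
Reactants: 15 [3-(tert-butyldimethylsilyloxy)-2-[3-(tert-butyldimethylsilyloxy)-5-methylphenoxy]-5-methoxyphenyl]methyl hexadecanoate
Product: 16 [3-hydroxy-2-(3-hydroxy-5-methylphenoxy)-5-methoxyphenyl]methyl hexadecanoate (betaethrin H)
Conditions: Bu4NF, AcOH, THF, 0 °C
Reagents that add atoms: none
Why: Fluoride-mediated cleavage of both aryl silyl ethers, buffered with AcOH, should leave the benzylic palmitate untouched, and no quinone methide can form because neither freed phenol is ortho or para to the benzylic carbon.

**Compound list**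
1 | 3-bromo-5-methylphenol | Cc1cc(O)cc(Br)c1 | starting material
2 | tert-butyl(3-bromo-5-methylphenoxy)dimethylsilane | Cc1cc(Br)cc(O[Si](C)(C)C(C)(C)C)c1 | intermediate
3 | [3-(tert-butyldimethylsilyloxy)-5-methylphenyl]lithium | [Li]c1cc(C)cc(O[Si](C)(C)C(C)(C)C)c1 | intermediate
4 | lithium [3-(tert-butyldimethylsilyloxy)-5-methylphenyl]triisopropoxyborate | CC(C)O[B-](OC(C)C)(OC(C)C)c1cc(C)cc(O[Si](C)(C)C(C)(C)C)c1.[Li+] | intermediate
5 | [3-(tert-butyldimethylsilyloxy)-5-methylphenyl]boronic acid | Cc1cc(B(O)O)cc(O[Si](C)(C)C(C)(C)C)c1 | intermediate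
6 | 2,6-dibromo-4-methoxyphenol | COc1cc(Br)c(O)c(Br)c1 | starting material
7 | 1,3-dibromo-2-[3-(tert-butyldimethylsilyloxy)-5-methylphenoxy]-5-methoxybenzene | COc1cc(Br)c(Oc2cc(C)cc(O[Si](C)(C)C(C)(C)C)c2)c(Br)c1 | intermediate
8 | {3-bromo-2-[3-(tert-butyldimethylsilyloxy)-5-methylphenoxy]-5-methoxyphenyl}lithium | COc1cc(Br)c(Oc2cc(C)cc(O[Si](C)(C)C(C)(C)C)c2)c([Li])c1 | intermediate
9 | lithium {3-bromo-2-[3-(tert-butyldimethylsilyloxy)-5-methylphenoxy]-5-methoxyphenyl}trimethoxyborate | COc1cc(Br)c(Oc2cc(C)cc(O[Si](C)(C)C(C)(C)C)c2)c([B-](OC)(OC)OC)c1.[Li+] | intermediate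
10 | 3-bromo-2-[3-(tert-butyldimethylsilyloxy)-5-methylphenoxy]-5-methoxyphenol | COc1cc(Br)c(Oc2cc(C)cc(O[Si](C)(C)C(C)(C)C)c2)c(O)c1 | intermediate
11 | tert-butyl{3-bromo-2-[3-(tert-butyldimethylsilyloxy)-5-methylphenoxy]-5-methoxyphenoxy}dimethylsilane | COc1cc(Br)c(Oc2cc(C)cc(O[Si](C)(C)C(C)(C)C)c2)c(O[Si](C)(C)C(C)(C)C)c1 | intermediate
12 | hexadecanoyl chloride (palmitoyl chloride) | CCCCCCCCCCCCCCCC(=O)Cl | starting material
13 | paraformaldehyde (formaldehyde source) | C=O | starting material
14 | chloromethyl hexadecanoate | CCCCCCCCCCCCCCCC(=O)OCCl | intermediate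
15 | [3-(tert-butyldimethylsilyloxy)-2-[3-(tert-butyldimethylsilyloxy)-5-methylphenoxy]-5-methoxyphenyl]methyl hexadecanoate | CCCCCCCCCCCCCCCC(=O)OCc1cc(OC)cc(O[Si](C)(C)C(C)(C)C)c1Oc1cc(C)cc(O[Si](C)(C)C(C)(C)C)c1 | intermediate
16 | [3-hydroxy-2-(3-hydroxy-5-methylphenoxy)-5-methoxyphenyl]methyl hexadecanoate (betaethrin H) | CCCCCCCCCCCCCCCC(=O)OCc1cc(OC)cc(O)c1Oc1cc(C)cc(O)c1 | target

**Step count**
Total: 7 steps. Longest linear sequence: 7 steps (1 to 16 through steps 1–7); compound 6 enters at step 3 and compounds 12 and 13 at step 6.

**Steps most likely to fail**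

Step 6. Oxidative addition of low-valent nickel at the electron-rich C–Br bond flanked by the aryloxy group may be slow, so that reductive dimerisation or hydrodechlorination of the chloromethyl ester and hydrodebromination of the arene take over. The fallback builds the same bond by polar, stepwise chemistry and sets out from 11. Lithium–bromine exchange (n-BuLi, THF, −78 °C) and formylation with DMF should give 3-(tert-butyldimethylsilyloxy)-2-[3-(tert-butyldimethylsilyloxy)-5-methylphenoxy]-5-methoxybenzaldehyde F1. Reduction with NaBH4 (EtOH/THF, 0 °C) should give [3-(tert-butyldimethylsilyloxy)-2-[3-(tert-butyldimethylsilyloxy)-5-methylphenoxy]-5-methoxyphenyl]methanol F2. Acylation with 12 (pyridine, DMAP cat., CH2Cl2, 0 °C) comes back to the route at 15.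

Step 3. Transmetalation and C–O bond formation at copper may be slow for the di-ortho-bromo phenoxide, so that protodeboronation or oxidative homocoupling of the boronic acid and oxidation of the electron-rich phenol compete. The fallback is a metal-free arylation at trivalent iodine and sets out from 5 and 6. Treatment of 5 with 1-(diacetoxyiodo)-4-methoxybenzene and BF3·OEt2 (CH2Cl2, −30 °C) should give (4-methoxyphenyl)[3-(tert-butyldimethylsilyloxy)-5-methylphenyl]iodonium tetrafluoroborate F3. Its reaction with the potassium phenoxide of 6 (KOt-Bu, THF, rt) should transfer the less electron-rich ring B aryl by ligand coupling and comes back to the route at 7.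

Step 4. The halogen–lithium exchange may be incomplete or go twice, the aryllithium may be protonated before borylation or lose lithium aryloxide, or the silyl ether may be lost during oxidation. The fallback carries the C3 oxygen as a latent aldehyde and sets out from 5. Chan–Lam coupling of 5 with commercial 3-bromo-2-hydroxy-5-methoxybenzaldehyde (conditions of step 3) should give 3-bromo-2-[3-(tert-butyldimethylsilyloxy)-5-methylphenoxy]-5-methoxybenzaldehyde F4. Baeyer–Villiger oxidation (mCPBA, CH2Cl2, rt) should give 3-bromo-2-[3-(tert-butyldimethylsilyloxy)-5-methylphenoxy]-5-methoxyphenyl formate F5. Mild methanolysis (Et3N, MeOH, rt) comes back to the route at 10.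

**Further compounds**
F1 | step 6 | 3-(tert-butyldimethylsilyloxy)-2-[3-(tert-butyldimethylsilyloxy)-5-methylphenoxy]-5-methoxybenzaldehyde | COc1cc(C=O)c(Oc2cc(C)cc(O[Si](C)(C)C(C)(C)C)c2)c(O[Si](C)(C)C(C)(C)C)c1
F2 | step 6 | [3-(tert-butyldimethylsilyloxy)-2-[3-(tert-butyldimethylsilyloxy)-5-methylphenoxy]-5-methoxyphenyl]methanol | COc1cc(CO)c(Oc2cc(C)cc(O[Si](C)(C)C(C)(C)C)c2)c(O[Si](C)(C)C(C)(C)C)c1
F3 | step 3 | (4-methoxyphenyl)[3-(tert-butyldimethylsilyloxy)-5-methylphenyl]iodonium tetrafluoroborate | COc1ccc([I+]c2cc(C)cc(O[Si](C)(C)C(C)(C)C)c2)cc1.F[B-](F)(F)F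
F4 | step 4 | 3-bromo-2-[3-(tert-butyldimethylsilyloxy)-5-methylphenoxy]-5-methoxybenzaldehyde | COc1cc(Br)c(Oc2cc(C)cc(O[Si](C)(C)C(C)(C)C)c2)c(C=O)c1
F5 | step 4 | 3-bromo-2-[3-(tert-butyldimethylsilyloxy)-5-methylphenoxy]-5-methoxyphenyl formate | COc1cc(Br)c(Oc2cc(C)cc(O[Si](C)(C)C(C)(C)C)c2)c(OC=O)c1
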